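**Plan**

1. Retrosynthesis: first the bond between ring carbon C1 (the tertiary carbinol) and the 1,1-disubstituted alkene carbon of the side chain is cut. This carbonyl addition leads back to (3S,4S)-4-bromo-3-chloro-4-methylcyclohexanone and an alkenyl metal that carries the (R)-carbinol as a silyl ether. Then the ring bond C5–C6 of that ketone is cut (C5 is the CH2 next to the C(CH3)Br carbon C4, C6 the CH2 next to the carbonyl carbon C1), which leads back to open-chain (S)-1-bromo-4-chloro-5-methylhex-5-en-2-one.
2. Enabling feature: C4 is a tertiary C–Br carbon that bears the methyl group and is flanked by C5, and C6 is alpha to C1, which can be a ketone. An α-keto radical at C6 therefore adds to the CH2 end of an isopropenyl group (C5=C4), and the tertiary C4 radical takes up bromine. One event makes the only ring, its C5–C6 bond and the C–Br bond, with bromine on the more substituted carbon next to C3–Cl.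
3. Forward: acetate aldol, amide exchange, invertive chlorination and bromomethyl homologation give the bromo ketone (fragment A). A 6-endo bromine atom-transfer radical cyclisation closes the cyclohexanone. The alkenylcerium reagent from fragment B (four steps from 2,3-dibromopropene) is added to the ketone, and desilylation gives the target.
4. Stereochemistry: C3–Cl comes from an auxiliary-controlled aldol carbinol by SN2 inversion. C4–Br is relayed from C3 by anti delivery of bromine. C1 is relayed from the axial C3–Cl by equatorial attack. The remote side-chain carbinol is set by oxazaborolidine-catalysed reduction.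
5. Handling rule: β-chloro carbonyl intermediates lose HCl easily, so no amine or alkoxide base is used once the chloride is in place.

Key step: step 5

Assumption: (R)-2-hydroxy-1,2,2-triphenylethyl acetate is taken to induce the same facial sense with methacrolein as it does with saturated α-branched aldehydes, because isopropenyl and isopropyl are sterically alike.

**Route**

Step 1
Reactants: 1 (R)-2-hydroxy-1,2,2-triphenylethyl acetate; 2 methacrolein
Product: 4 (R)-2-hydroxy-1,2,2-triphenylethyl (R)-3-hydroxy-4-methylpent-4-enoate, via the dilithium ester enolate 3 (not isolated)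
Conditions: LiN(iPr)2 (2.2 equiv), THF, −78 to 0 °C; then 2, THF/2-methylbutane, −125 °C; aq NH4Cl
Reagents that add atoms: none
Why: Acetate aldol addition of the doubly lithiated triphenylglycol acetate (HYTRA aldol), in which the enolate adds 1,2 to the enal, the (R)-auxiliary should shield one enolate face so that the (3R)-carbinol forms as it does with isobutyraldehyde, and the crystalline adduct can be freed from the minor diastereomer by recrystallisation.

Step 2
Reactants: 4 (R)-2-hydroxy-1,2,2-triphenylethyl (R)-3-hydroxy-4-methylpent-4-enoate
Product: 5 (R)-3-hydroxy-N-methoxy-N,4-dimethylpent-4-enamide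
Conditions: MeNH(OMe)·HCl, AlMe3 (excess), CH2Cl2, 0 °C to rt; Rochelle salt work-up
Reagents that add atoms: N,O-dimethylhydroxylamine hydrochloride, CNOC.Cl
Why: Aminolysis of the ester by the aluminium amide made from AlMe3 and the amine hydrochloride (Weinreb amidation), helped by the neighbouring hydroxyl groups of the glycol ester, releases the recoverable auxiliary diol and leaves the carbinol center untouched.

Step 3
Reactants: 5 (R)-3-hydroxy-N-methoxy-N,4-dimethylpent-4-enamide
Product: 6 (S)-3-chloro-N-methoxy-N,4-dimethylpent-4-enamide
Conditions: PPh3, hexachloroacetone, CH2Cl2, 0 °C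
Reagents that add atoms: hexachloroacetone, ClC(Cl)(Cl)C(=O)C(Cl)(Cl)Cl
Why: Appel-type deoxychlorination in which chloride displaces the alkoxyphosphonium group in an SN2 step with inversion to give the (S)-allylic chloride, the hexachloroacetone variant being chosen because it converts secondary allylic alcohols under neutral conditions without allylic transposition.

Step 4
Reactants: 6 (S)-3-chloro-N-methoxy-N,4-dimethylpent-4-enamide
Product: 8 (S)-1-bromo-4-chloro-5-methylhex-5-en-2-one, via lithium hemiaminal alkoxide 7 (not isolated)
Conditions: BrCH2I (1.5 equiv), MeLi·LiBr (1.4 equiv, slow addition), THF, −78 °C; sat. aq NH4Cl at −78 °C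
Reagents that add atoms: bromoiodomethane, BrCI
Why: Iodine–lithium exchange gives bromomethyllithium, which adds once to the N-methoxy-N-methylamide (carbenoid homologation to an α-halo ketone) because the chelated adduct 7 survives until the cold quench, and the low temperature and short exposure should keep deprotonation next to the amide and loss of HCl at bay.

Step 5
Reactants: 8 (S)-1-bromo-4-chloro-5-methylhex-5-en-2-one
Product: 9 (3S,4S)-4-bromo-3-chloro-4-methylcyclohexan-1-one
Conditions: CuBr (10 mol %), tris(2-pyridylmethyl)amine (TPMA, 10 mol %), degassed ClCH2CH2Cl (0.02 M), 40 °C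
Reagents that add atoms: none
Why: The monovalent copper complex CuBr/TPMA reversibly abstracts bromine from the α-bromo ketone to give the electrophilic α-keto radical at C1 of 8, which adds to the CH2 terminus (C6) of the 2-methylallyl chloride unit and so closes the cyclohexanone, and the tertiary radical formed at C5 takes bromine back from the divalent copper complex CuBr2/TPMA, a copper-catalysed atom-transfer radical cyclisation of the Kharasch type. The closest known reaction type is the 6-endo halogen atom-transfer cyclisation of α-halo ketones and α-bromo β-keto esters that hold the carbonyl inside the forming ring and end in a 1,1-disubstituted alkene, which gives 4-halo-4-methylcyclohexanones. The ring closes in the 6-endo-trig mode, and the selectivity over 5-exo that the step needs is secured by the methyl group on the internal alkene carbon, which hinders attack there and makes the endo adduct radical tertiary, and by the sp2 carbonyl carbon in the tether, which strains the 5-exo transition state. The only new stereocenter is the C–Br carbon: in the 2-chloro-1-methylcyclohexyl radical the β C–Cl bond should stand axial, in line with the half-filled orbital, so that bromine is delivered axially to the opposite face and the trans-diaxial bromochloride with equatorial methyl, (3S,4S)-9, should predominate. The chloride-bearing center is not touched, no base is present that could expel HCl from the β-chloro ketone, and high dilution keeps addition to the alkene of a second molecule slow.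

Step 6
Reactants: 10 N-methoxy-N-methylacetamide; 11 2,3-dibromopropene
Product: 13 4-bromo-N-methoxy-N-methylpent-4-enamide, via lithium amide enolate 12 (not isolated)
Conditions: LiN(iPr)2, THF, −78 °C; then 11, −78 to −30 °C
Reagents that add atoms: none
Why: SN2 alkylation of the lithium amide enolate at the allylic C–Br bond of 2,3-dibromopropene, whose vinylic bromide is inert, installs the 2-bromoallyl unit that later becomes the alkenyl nucleophile.

Step 7
Reactants: 13 4-bromo-N-methoxy-N-methylpent-4-enamide
Product: 15 6-bromo-2-methylhepta-1,6-dien-3-one, via bromomagnesium hemiaminal alkoxide 14 (not isolated)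
Conditions: CH2=C(CH3)MgBr (1.5 equiv), THF, 0 °C; inverse quench into cold 1 M HCl
Reagents that add atoms: isopropenylmagnesium bromide, C=C(C)[Mg]Br
Why: Weinreb ketone synthesis in which the chelated magnesium adduct 14 prevents a second addition and the inverse quench into cold acid protonates the released N,O-dimethylhydroxylamine before it can add to the enone.

Step 8
Reactants: 15 6-bromo-2-methylhepta-1,6-dien-3-one
Product: 16 (R)-6-bromo-2-methylhepta-1,6-dien-3-ol
Conditions: (S)-2-methyl-CBS-oxazaborolidine (15 mol %), catecholborane, toluene, −78 °C; aq NaOH work-up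
Reagents that add atoms: none
Why: Corey–Bakshi–Shibata reduction in which the conjugated isopropenyl group takes the role of the large substituent, so that the (S)-oxazaborolidine should deliver hydride to the face that gives the (R)-allylic alcohol, while catecholborane at −78 °C leaves both alkenes alone.

Step 9
Reactants: 16 (R)-6-bromo-2-methylhepta-1,6-dien-3-ol
Product: 17 (R)-[(6-bromo-2-methylhepta-1,6-dien-3-yl)oxy]triethylsilane
Conditions: Et3SiCl, imidazole, CH2Cl2, 0 °C to rt
Reagents that add atoms: chlorotriethylsilane, CC[Si](Cl)(CC)CC
Why: Imidazole-promoted silylation of the secondary alcohol masks the acidic proton for the lithiation and gives an ether that can be removed later without base.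

Step 10
Reactants: 17 (R)-[(6-bromo-2-methylhepta-1,6-dien-3-yl)oxy]triethylsilane; 9 (3S,4S)-4-bromo-3-chloro-4-methylcyclohexan-1-one
Product: 20 (1S,3S,4S)-4-bromo-3-chloro-4-methyl-1-[(5R)-6-methyl-5-(triethylsilyloxy)hepta-1,6-dien-2-yl]cyclohexan-1-ol, via alkenyllithium 18 (not isolated), via alkenylcerium dichloride 19 (not isolated)
Conditions: 17 (1.6 equiv), t-BuLi (3.2 equiv), Et2O, −78 °C; anhydrous CeCl3 (1.7 equiv), THF, −78 °C; then 9 (1.0 equiv), THF, −78 °C; aq NH4Cl at −78 °C
Reagents that add atoms: none
Why: Bromine–lithium exchange gives the alkenyllithium, and transmetalation to the weakly basic alkenylcerium reagent allows 1,2-addition to the easily enolised β-chloro ketone without loss of HCl; in the preferred chair of 9 bromine and chlorine are trans-diaxial and the methyl group equatorial, the axial C3–Cl bond blocks the axial trajectory, and equatorial attack should give the axial hydroxyl cis to chlorine, the (1S)-carbinol.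

Step 11
Reactants: 20 (1S,3S,4S)-4-bromo-3-chloro-4-methyl-1-[(5R)-6-methyl-5-(triethylsilyloxy)hepta-1,6-dien-2-yl]cyclohexan-1-ol
Product: 21 (1S,3S,4S)-4-bromo-3-chloro-1-[(5R)-5-hydroxy-6-methylhepta-1,6-dien-2-yl]-4-methylcyclohexan-1-ol
Conditions: HF·pyridine, pyridine, THF, 0 °C
Reagents that add atoms: none
Why: Fluoride-mediated cleavage of the secondary triethylsilyl ether under buffered, non-basic conditions should spare the tertiary bromide, the secondary chloride and the tertiary allylic alcohol.

**Compound list**

1 | (R)-2-hydroxy-1,2,2-triphenylethyl acetate | CC(=O)O[C@H](c1ccccc1)C(O)(c1ccccc1)c1ccccc1 | starting material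
2 | methacrolein (2-methylprop-2-enal) | C=C(C)C=O | starting material
3 | dilithium ester enolate of 1 | C=C(O[Li])O[C@H](c1ccccc1)C(O[Li])(c1ccccc1)c1ccccc1 | intermediate (not isolated)
4 | (R)-2-hydroxy-1,2,2-triphenylethyl (R)-3-hydroxy-4-methylpent-4-enoate | C=C(C)[C@H](O)CC(=O)O[C@H](c1ccccc1)C(O)(c1ccccc1)c1ccccc1 | intermediate
5 | (R)-3-hydroxy-N-methoxy-N,4-dimethylpent-4-enamide | C=C(C)[C@H](O)CC(=O)N(C)OC | intermediate
6 | (S)-3-chloro-N-methoxy-N,4-dimethylpent-4-enamide | C=C(C)[C@@H](Cl)CC(=O)N(C)OC | intermediate
7 | lithium hemiaminal alkoxide from 6 and bromomethyllithium | C=C(C)[C@@H](Cl)CC(O[Li])(CBr)N(C)OC | intermediate (not isolated)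
8 | (S)-1-bromo-4-chloro-5-methylhex-5-en-2-one | C=C(C)[C@@H](Cl)CC(=O)CBr | intermediate
9 | (3S,4S)-4-bromo-3-chloro-4-methylcyclohexan-1-one | O=C1CC[C@](C)(Br)[C@@H](Cl)C1 | intermediate
10 | N-methoxy-N-methylacetamide | CC(=O)N(C)OC | starting material
11 | 2,3-dibromopropene | C=C(Br)CBr | starting material
12 | lithium enolate of 10 | C=C(O[Li])N(C)OC | intermediate (not isolated)
13 | 4-bromo-N-methoxy-N-methylpent-4-enamide | C=C(Br)CCC(=O)N(C)OC | intermediate
14 | bromomagnesium hemiaminal alkoxide from 13 | C=C(C)C(O[Mg]Br)(CCC(Br)=C)N(C)OC | intermediate (not isolated)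
15 | 6-bromo-2-methylhepta-1,6-dien-3-one | C=C(C)C(=O)CCC(Br)=C | intermediate
16 | (R)-6-bromo-2-methylhepta-1,6-dien-3-ol | C=C(C)[C@H](O)CCC(Br)=C | intermediate
17 | (R)-[(6-bromo-2-methylhepta-1,6-dien-3-yl)oxy]triethylsilane | C=C(C)[C@H](O[Si](CC)(CC)CC)CCC(Br)=C | intermediate
18 | alkenyllithium from 17 | [Li]C(=C)CC[C@@H](O[Si](CC)(CC)CC)C(C)=C | intermediate (not isolated)
19 | alkenylcerium dichloride from 18 | Cl[Ce](Cl)C(=C)CC[C@@H](O[Si](CC)(CC)CC)C(C)=C | intermediate (not isolated)
20 | (1S,3S,4S)-4-bromo-3-chloro-4-methyl-1-[(5R)-6-methyl-5-(triethylsilyloxy)hepta-1,6-dien-2-yl]cyclohexan-1-ol | C=C(C)[C@H](O[Si](CC)(CC)CC)CCC(=C)[C@]1(O)CC[C@](C)(Br)[C@@H](Cl)C1 | intermediate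
21 | (1S,3S,4S)-4-bromo-3-chloro-1-[(5R)-5-hydroxy-6-methylhepta-1,6-dien-2-yl]-4-methylcyclohexan-1-ol | C=C(C)[C@H](O)CCC(=C)[C@]1(O)CC[C@](C)(Br)[C@@H](Cl)C1 | target

**Step count**

Total step count: 11. Longest linear sequence: 7 steps (steps 1 to 5, then 10 and 11). Fragment B takes 4 steps (6 to 9).

**Steps most likely to fail**

Step 5 (key cyclisation). The copper complex may return bromine too slowly, so that the radical is reduced or adds to a second molecule. Bromine may also be delivered with poor facial selectivity, or HCl may be lost from the β-chloro ketone. The fallback sets out from 6 and comes back at 9. It uses a doubly activated radical precursor in a Lewis-acid-promoted chain process at low temperature. Compound 6 is reduced with iBu2AlH (CH2Cl2, −78 °C) to (S)-3-chloro-4-methylpent-4-enal F1. This aldehyde is homologated with tert-butyl diazoacetate and catalytic SnCl2 (Roskamp reaction) to tert-butyl (S)-5-chloro-6-methyl-3-oxohept-6-enoate F2. Bromination with N-bromosuccinimide gives tert-butyl (5S)-2-bromo-5-chloro-6-methyl-3-oxohept-6-enoate F3. Triethylborane and air with Mg(ClO4)2 at −78 °C should then bring about the 6-endo bromine-transfer cyclisation to tert-butyl (4S,5S)-5-bromo-4-chloro-5-methyl-2-oxocyclohexane-1-carboxylate F4. Trifluoroacetic acid followed by gentle warming removes the tert-butyl group and carbon dioxide to give 9.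

Step 10 (fragment union). The organometallic may enolise the β-chloro ketone, which would lead to E1cB loss of HCl, or the addition may show poor facial selectivity. The fallback sets out from 9 and comes back at 21. It replaces the alkenyl nucleophile by a small, weakly basic acetylide and builds the side chain afterwards. Compound 9 takes up ethynylmagnesium bromide precomplexed with CeCl3 (THF, −78 °C), again from the equatorial direction, to give (1S,3S,4S)-4-bromo-3-chloro-1-ethynyl-4-methylcyclohexan-1-ol F5. The coupling partner is 2-methylpenta-1,4-dien-3-ol F6, made from methacrolein 2 and vinylmagnesium bromide. A ruthenium-catalysed redox coupling of the terminal alkyne with this allylic alcohol ([CpRu(MeCN)3]PF6, acetone, room temperature; Alder-ene type) joins the internal alkyne carbon to the vinyl terminus and turns the carbinol of the partner into a ketone. The product is the branched enone 6-[(1S,3S,4S)-4-bromo-3-chloro-1-hydroxy-4-methylcyclohexyl]-2-methylhepta-1,6-dien-3-one F7. Corey–Bakshi–Shibata reduction as in step 8 then sets the (R)-carbinol and gives 21 directly.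

Step 4 (bromomethyl ketone). The carbenoid or MeLi may deprotonate next to the amide, which would be followed by loss of chloride, or MeLi itself may attack the amide. The fallback sets out from 6 and comes back at 8. It brominates an enol ether electrophilically instead of using a nucleophilic carbenoid. MeMgBr (THF, −40 °C) converts 6 into (S)-4-chloro-5-methylhex-5-en-2-one F8. Kinetic enolisation on the methyl side with LiN(SiMe3)2 in the presence of Me3SiCl at −78 °C gives (S)-[(4-chloro-5-methylhexa-1,5-dien-2-yl)oxy]trimethylsilane F9. N-Bromosuccinimide (THF, −78 °C) brominates the terminal enol ether carbon to give 8.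

**Further compounds**

F1 | step 5 | (S)-3-chloro-4-methylpent-4-enal | C=C(C)[C@@H](Cl)CC=O
F2 | step 5 | tert-butyl (S)-5-chloro-6-methyl-3-oxohept-6-enoate | C=C(C)[C@@H](Cl)CC(=O)CC(=O)OC(C)(C)C
F3 | step 5 | tert-butyl (5S)-2-bromo-5-chloro-6-methyl-3-oxohept-6-enoate | C=C(C)[C@@H](Cl)CC(=O)C(Br)C(=O)OC(C)(C)C
F4 | step 5 | tert-butyl (4S,5S)-5-bromo-4-chloro-5-methyl-2-oxocyclohexane-1-carboxylate | O=C1C(C(=O)OC(C)(C)C)C[C@](C)(Br)[C@@H](Cl)C1
F5 | step 10 | (1S,3S,4S)-4-bromo-3-chloro-1-ethynyl-4-methylcyclohexan-1-ol | C#C[C@]1(O)CC[C@](C)(Br)[C@@H](Cl)C1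
F6 | step 10 | 2-methylpenta-1,4-dien-3-ol | C=CC(O)C(C)=C
F7 | step 10 | 6-[(1S,3S,4S)-4-bromo-3-chloro-1-hydroxy-4-methylcyclohexyl]-2-methylhepta-1,6-dien-3-one | C=C(C)C(=O)CCC(=C)[C@]1(O)CC[C@](C)(Br)[C@@H](Cl)C1
F8 | step 4 | (S)-4-chloro-5-methylhex-5-en-2-one | C=C(C)[C@@H](Cl)CC(C)=O
F9 | step 4 | (S)-[(4-chloro-5-methylhexa-1,5-dien-2-yl)oxy]trimethylsilane | C=C(C)[C@@H](Cl)CC(=C)O[Si](C)(C)C
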